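Assumptions: the SMILES was read as the natural 2,3-trans (2R,3R) dihydroflavonol (checked by CIP analysis), and each telescoped one-pot sequence (metalation/transmetalation/coupling, borylation/oxidation, desilylation/acidolysis) is counted as one step.

## Retrosynthetic overview

1. The target comes from global deprotection of a per-protected trans-dihydroflavonol. Its C2–aryl bond and both stereocentres come from a Pd-catalysed asymmetric conjugate arylation of a 6-benzyl-3-alkoxychromone with a 4-oxygenated phenylboronic acid (B ring added last).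
2. The chromone (ring C) comes from an o-hydroxyaryl α-alkoxymethyl ketone plus DMF-DMA (C2 carbon). The ketone comes from an o-bromophenol (aryl magnesiate) and a glycolate Weinreb amide.
3. The phenol that becomes O1 comes from sterically controlled Ir-catalysed C–H borylation/oxidation of a 2-benzylresorcinol bis-MOM ether. This differentiates the ring oxygen from the two oxygens flanking the benzyl group and fixes 6- rather than 8-benzyl regiochemistry.
4. The diarylmethane comes from directed ortho-metalation of resorcinol bis-MOM ether and Negishi coupling with a p-cresol-derived benzyl bromide.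
5. Ring order: A ring (from resorcinol) elaborated first, then C ring (chromone), then B ring. Four building blocks: p-cresol, resorcinol, methyl glycolate, 4-bromophenol.

## Route

### Fragment A: benzyl bromide

**Step 1**
Reactants: 1, p-cresol
Product: 2, triisopropyl(4-methylphenoxy)silane
Conditions: TIPSCl, imidazole, DMF, rt
Reagents that add atoms: triisopropylsilyl chloride, CC(C)[Si](Cl)(C(C)C)C(C)C
Why: Imidazole-promoted O-silylation of a phenol; the bulky aryl TIPS ether tolerates radical bromination and organometallics and later shields this ring from Ir borylation.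

**Step 2**
Reactants: 2, triisopropyl(4-methylphenoxy)silane
Product: 3, [4-(bromomethyl)phenoxy]triisopropylsilane (used crude)
Conditions: NBS, AIBN (5 mol%), PhCF3, 85 °C
Reagents that add atoms: N-bromosuccinimide, O=C1CCC(=O)N1Br
Why: Wohl–Ziegler radical bromination selects the benzylic C–H, and the bulky OTIPS group disfavours ring bromination.

### Fragment B: A ring

**Step 3**
Reactants: 4, resorcinol
Product: 5, 1,3-bis(methoxymethoxy)benzene
Conditions: MOMCl, i-Pr2NEt, CH2Cl2, 0 °C → rt
Reagents that add atoms: chloromethyl methyl ether, COCCl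
Why: Standard MOM protection of both phenols, installing two strong directed-metalation groups.

**Step 4**
Reactants: 5, 1,3-bis(methoxymethoxy)benzene; 3, [4-(bromomethyl)phenoxy]triisopropylsilane
Product: 6, {4-[2,6-bis(methoxymethoxy)benzyl]phenoxy}triisopropylsilane
Conditions: n-BuLi, THF, 0 °C; ZnCl2, 0 °C → rt; then 3, Pd2(dba)3 (1.5 mol%), SPhos (6 mol%), THF, 50 °C
Reagents that add atoms: none
Why: Directed ortho-metalation occurs at C2 between the two OMOM groups, and after Li→Zn transmetalation a Negishi sp2–sp3 coupling with the benzyl bromide forms the diarylmethane bond.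

**Step 5**
Reactants: 6, {4-[2,6-bis(methoxymethoxy)benzyl]phenoxy}triisopropylsilane
Product: 7, 3,5-bis(methoxymethoxy)-4-[4-(triisopropylsilyloxy)benzyl]phenol
Conditions: [Ir(OMe)(cod)]2 (1.5 mol%), dtbpy (3 mol%), B2pin2 (0.8 equiv), THF, 80 °C; then 30% H2O2, aq NaOH, 0 °C
Reagents that add atoms: hydrogen peroxide, OO (supplies the phenolic O; B2pin2 is transient and leaves no atoms)
Why: Sterically governed Ir-catalysed C–H borylation hits the only C–H with no ortho substituent (C5 of the resorcinol ring; every C–H of the silyloxybenzyl ring is ortho-substituted), and C–B oxidation gives the one free phenol that will become O1.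

**Step 6**
Reactants: 7, 3,5-bis(methoxymethoxy)-4-[4-(triisopropylsilyloxy)benzyl]phenol
Product: 8, 2-bromo-3,5-bis(methoxymethoxy)-4-[4-(triisopropylsilyloxy)benzyl]phenol
Conditions: NBS (1.0 equiv), CH2Cl2, −78 → −40 °C, dark
Reagents that add atoms: N-bromosuccinimide, O=C1CCC(=O)N1Br
Why: Electrophilic aromatic bromination ortho to the free OH; the two open positions of this ring are equivalent, so a single regioisomer forms.

### Fragment C: Weinreb amide

**Step 7**
Reactants: 9, methyl glycolate
Product: 10, methyl 2-(methoxymethoxy)acetate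
Conditions: MOMCl, i-Pr2NEt, CH2Cl2, 0 °C → rt
Reagents that add atoms: chloromethyl methyl ether, COCCl
Why: Standard MOM protection of a primary alcohol, carrying the future 3-OH in masked form.

**Step 8**
Reactants: 10, methyl 2-(methoxymethoxy)acetate
Product: 11, N-methoxy-2-(methoxymethoxy)-N-methylacetamide
Conditions: MeNH(OMe)·HCl, i-PrMgCl, THF, −20 °C
Reagents that add atoms: N,O-dimethylhydroxylamine hydrochloride, CNOC.Cl
Why: Ester-to-Weinreb-amide aminolysis by the magnesium amide of N,O-dimethylhydroxylamine.

### Union and C ring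

**Step 9**
Reactants: 8, 2-bromo-3,5-bis(methoxymethoxy)-4-[4-(triisopropylsilyloxy)benzyl]phenol; 11, N-methoxy-2-(methoxymethoxy)-N-methylacetamide
Product: 12, 1-{6-hydroxy-2,4-bis(methoxymethoxy)-3-[4-(triisopropylsilyloxy)benzyl]phenyl}-2-(methoxymethoxy)ethan-1-one
Conditions: i-PrMgCl (1.05 equiv), THF, 0 °C; n-BuLi (2.1 equiv), −20 °C; 11 (2.5 equiv), −20 °C → rt; aq NH4Cl
Reagents that add atoms: none
Why: Phenol deprotonation then Br/Mg exchange through a lithium magnesiate gives the unprotected ortho-metalated phenoxide, and Weinreb ketone synthesis (chelated tetrahedral intermediate) stops at the ketone.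

**Step 10**
Reactants: 12, the o-hydroxyaryl α-(methoxymethoxy)methyl ketone
Product: 13, 3,5,7-tris(methoxymethoxy)-6-[4-(triisopropylsilyloxy)benzyl]-4H-chromen-4-one
Conditions: DMF-DMA (3 equiv), toluene, 90 °C; then SiO2, CH2Cl2, rt
Reagents that add atoms: N,N-dimethylformamide dimethyl acetal, COC(OC)N(C)C (supplies C2)
Why: Enaminone formation at the α-CH2 followed by intramolecular addition–elimination of the ortho phenol (loss of Me2NH) closes the chromone ring; only the borylation-derived OH is free, so the benzyl group ends up at C6.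

### Fragment D: boronic acid

**Step 11**
Reactants: 14, 4-bromophenol
Product: 15, 1-bromo-4-(methoxymethoxy)benzene
Conditions: MOMCl, i-Pr2NEt, CH2Cl2, 0 °C → rt
Reagents that add atoms: chloromethyl methyl ether, COCCl
Why: Standard MOM protection of the phenol.

**Step 12**
Reactants: 15, 1-bromo-4-(methoxymethoxy)benzene
Product: 16, [4-(methoxymethoxy)phenyl]boronic acid
Conditions: n-BuLi, THF, −78 °C; B(Oi-Pr)3; aq NH4Cl
Reagents that add atoms: triisopropyl borate, CC(C)OB(OC(C)C)OC(C)C; water, O
Why: Br/Li exchange, electrophilic borylation with a trialkyl borate and mild hydrolysis (MOM survives the near-neutral work-up).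

### Key coupling and end game

**Step 13**
Reactants: 13, the 3-(methoxymethoxy)chromone; 16, [4-(methoxymethoxy)phenyl]boronic acid
Product: 17, (2R,3R)-3,5,7-tris(methoxymethoxy)-2-[4-(methoxymethoxy)phenyl]-6-[4-(triisopropylsilyloxy)benzyl]chroman-4-one (2,3-trans)
Conditions: 16 (2.5 equiv), Pd(OCOCF3)2 (10 mol%), (R)-t-BuPyOx (12 mol%), NH4PF6 (30 mol%), H2O (5 equiv), ClCH2CH2Cl, 60 °C; then Et3N, MeOH, 25 °C
Reagents that add atoms: none
Why: Proposed new method: Pd(II)/pyridine-oxazoline-catalysed asymmetric conjugate arylation of a 3-alkoxy (α-oxygenated) chromone, a substrate class not yet shown for this reaction; transmetalation gives cationic [(PyOx)Pd–Ar]+, and enantio-determining syn-migratory insertion of C2=C3 puts the aryl on the unsubstituted C2 (Re face) and Pd on C3; the α-alkoxy C-bound Pd enolate cannot β-hydride eliminate (C2–H is anti to Pd in the ring) and is protonolysed by water via the O-enolate, regenerating Pd(II); C3 is then equilibrated through the enol (Et3N/MeOH) to the diequatorial 2,3-trans isomer with C2 untouched; the (R)-ligand is chosen by analogy with the facial preference of this catalyst on cyclic enones (the antipode is used if the sense is reversed); closest known reaction: Pd–PyOx conjugate addition of arylboronic acids to chromones and cyclic enones (Hayashi–Miyaura-type 1,4-addition).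

**Step 14**
Reactants: 17, the protected (2R,3R)-dihydroflavonol
Product: 18, gericudranin E, (2R,3R)-3,5,7-trihydroxy-6-(4-hydroxybenzyl)-2-(4-hydroxyphenyl)chroman-4-one
Conditions: TBAF/AcOH (1:1), THF, 0 °C; then conc. HCl–MeOH (≈2 M), 45 °C (one pot)
Reagents that add atoms: none
Why: Buffered fluoride removes the aryl TIPS ether and acid-catalysed acetal cleavage removes all four MOM ethers; no basic phenoxide is generated, so quinone-methide or retro-oxa-Michael epimerisation is avoided and both stereocentres are retained.

## Compound list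

1 | p-cresol | Cc1ccc(O)cc1 | starting material
2 | triisopropyl(4-methylphenoxy)silane | Cc1ccc(O[Si](C(C)C)(C(C)C)C(C)C)cc1 | intermediate
3 | [4-(bromomethyl)phenoxy]triisopropylsilane | BrCc1ccc(O[Si](C(C)C)(C(C)C)C(C)C)cc1 | intermediate
4 | resorcinol | Oc1cccc(O)c1 | starting material
5 | 1,3-bis(methoxymethoxy)benzene | COCOc1cccc(OCOC)c1 | intermediate
6 | {4-[2,6-bis(methoxymethoxy)benzyl]phenoxy}triisopropylsilane | COCOc1cccc(OCOC)c1Cc1ccc(O[Si](C(C)C)(C(C)C)C(C)C)cc1 | intermediate
7 | 3,5-bis(methoxymethoxy)-4-[4-(triisopropylsilyloxy)benzyl]phenol | COCOc1cc(O)cc(OCOC)c1Cc1ccc(O[Si](C(C)C)(C(C)C)C(C)C)cc1 | intermediate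
8 | 2-bromo-3,5-bis(methoxymethoxy)-4-[4-(triisopropylsilyloxy)benzyl]phenol | COCOc1cc(O)c(Br)c(OCOC)c1Cc1ccc(O[Si](C(C)C)(C(C)C)C(C)C)cc1 | intermediate
9 | methyl glycolate | COC(=O)CO | starting material
10 | methyl 2-(methoxymethoxy)acetate | COCOCC(=O)OC | intermediate
11 | N-methoxy-2-(methoxymethoxy)-N-methylacetamide | COCOCC(=O)N(C)OC | intermediate
12 | 1-{6-hydroxy-2,4-bis(methoxymethoxy)-3-[4-(triisopropylsilyloxy)benzyl]phenyl}-2-(methoxymethoxy)ethan-1-one | COCOCC(=O)c1c(O)cc(OCOC)c(Cc2ccc(O[Si](C(C)C)(C(C)C)C(C)C)cc2)c1OCOC | intermediate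
13 | 3,5,7-tris(methoxymethoxy)-6-[4-(triisopropylsilyloxy)benzyl]-4H-chromen-4-one | O=c1c(OCOC)coc2cc(OCOC)c(Cc3ccc(O[Si](C(C)C)(C(C)C)C(C)C)cc3)c(OCOC)c12 | intermediate
14 | 4-bromophenol | Oc1ccc(Br)cc1 | starting material
15 | 1-bromo-4-(methoxymethoxy)benzene | COCOc1ccc(Br)cc1 | intermediate
16 | [4-(methoxymethoxy)phenyl]boronic acid | COCOc1ccc(B(O)O)cc1 | intermediate
17 | (2R,3R)-3,5,7-tris(methoxymethoxy)-2-[4-(methoxymethoxy)phenyl]-6-[4-(triisopropylsilyloxy)benzyl]chroman-4-one | O=C1c2c(cc(OCOC)c(Cc3ccc(O[Si](C(C)C)(C(C)C)C(C)C)cc3)c2OCOC)O[C@H](c2ccc(OCOC)cc2)[C@H]1OCOC | intermediate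
18 | gericudranin E, (2R,3R)-3,5,7-trihydroxy-6-(4-hydroxybenzyl)-2-(4-hydroxyphenyl)chroman-4-one | O=C1c2c(cc(O)c(Cc3ccc(O)cc3)c2O)O[C@H](c2ccc(O)cc2)[C@H]1O | target

## Summary

Total step count: 14.

Longest linear sequence: 9 steps (1 → 2 → 4 → 5 → 6 → 9 → 10 → 13 → 14, from p-cresol). The other chains are 8 steps (resorcinol), 6 steps (methyl glycolate) and 4 steps (4-bromophenol).

Three steps most likely to fail:

1. **Step 13 (proposed new conjugate arylation).** The α-alkoxy group may slow insertion or lower ee, protonation may give the 2,3-cis isomer first, and the C3 equilibration could erode ee through reversible ring opening.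
   Fallback (known chemistry): use N-methoxy-N-methylacetamide in step 9 to make the 2'-hydroxyacetophenone, then DMF-DMA to the 3-unsubstituted chromone. The established Pd(OCOCF3)2/t-BuPyOx asymmetric addition of 16 gives the (2S)-flavanone. Soft enolisation (TMSOTf, Et3N) and Rubottom oxidation of the silyl enol ether with DMDO (attack anti to the C2 aryl) installs the trans 3-OH, followed by the same deprotection.

2. **Step 9 (acylation of the hindered, phenoxide-bearing aryl magnesiate).** Competing butyl transfer or enolisation of 11 would return debrominated 7.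
   Fallback: ortho-formylate phenol 7 directly (MgCl2, Et3N, paraformaldehyde), add MOMOCH2Li (from MOMOCH2SnBu3/n-BuLi) to the salicylaldehyde, and oxidise the benzylic alcohol (MnO2) to ketone 12. This avoids the aryl-metal altogether.

3. **Step 4 (Negishi coupling of a di-ortho-substituted arylzinc with an ionisable benzyl bromide).** Slow transmetalation, bibenzyl formation or Zn-promoted Friedel–Crafts benzylation at the wrong carbon are possible.
   Fallback: quench lithiated 5 with DMF to 2,6-bis(methoxymethoxy)benzaldehyde, add the Grignard reagent of TIPS-protected 4-bromophenol, and remove the diaryl carbinol oxygen (acetylation, then Pd/C hydrogenolysis) to reach 6.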